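The target is disconnected at C9–C10 and C5–C6, which leaves ring A (C1–C5, C10) as a carvone-derived cyclohexenone. Its single stereocentre, the silyloxy-bearing C2, sits 1,3 to the enone β-carbon C10 and next to the ring is the methyl-bearing C5; the key step exploits this C2/C10/C5 array. In one flask, copper-catalysed vinyl addition at C10 and allylation of the resulting enolate at C5 set both ring-fusion stereocentres from C2 and attach the C9 aldehyde precursor and the C6–C8 (Z)-iodoallyl arm. The precursor is (R)-5-(tert-butyldimethylsilyloxy)-2-methylcyclohex-2-enone. Ring B is closed afterwards at C8–C9.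

Key step: step 6

Remarks: eremophilane numbering is used (ring A = C1–C5 and C10, ring B = C5–C10, C14/C15 = methyl groups on C5/C4); β is the face of C14, α the opposite face. Ethyl (Z)-3-iodoacrylate and (Z)-3-methylpent-2-enoic acid are assumed to be purchasable as single geometric isomers, and both Grignard reagents as THF solutions.

Step 1
Reactants: 1 (R)-(−)-carvone
Product: 4 (R)-5-acetoxy-2-methylcyclohex-2-en-1-one, via methoxy hydroperoxide 2 (not isolated), via peroxyacetate 3 (not isolated)
Conditions: O3, CH2Cl2/MeOH, −78 °C; then Ac2O, Et3N, DMAP (cat.), −78 °C → rt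
Reagents that add atoms: ozone, [O-][O+]=O; methanol, CO; acetic anhydride, CC(=O)OC(C)=O (acetyl group in intermediate 3 only)
Why: Ozonolysis of the electron-rich isopropenyl group in methanol should give the α-methoxy hydroperoxide, whose peracetate undergoes Criegee rearrangement with migration of the ring carbon from carbon to oxygen with retention, so the carvone stereocentre becomes the future C2 carbinol unchanged.

Step 2
Reactants: 4 (R)-5-acetoxy-2-methylcyclohex-2-en-1-one
Product: 5 (R)-5-hydroxy-2-methylcyclohex-2-en-1-one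
Conditions: K2CO3 (cat.), MeOH, 0 °C
Reagents that add atoms: none
Why: Carbonate-catalysed transesterification of the acetate to methanol, run cold and stopped early because the β-acyloxy ketone could otherwise eliminate and aromatise; the C–O bond at the stereocentre is not broken.

Step 3
Reactants: 5 (R)-5-hydroxy-2-methylcyclohex-2-en-1-one
Product: 6 (R)-5-(tert-butyldimethylsilyloxy)-2-methylcyclohex-2-en-1-one
Conditions: TBSCl, imidazole, DMF, 0 °C → rt
Reagents that add atoms: tert-butyldimethylsilyl chloride, CC(C)(C)[Si](C)(C)Cl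
Why: Imidazole-promoted silylation of a secondary alcohol under near-neutral conditions that avoid β-elimination; the stereocentre is not involved.

Step 4
Reactants: 7 ethyl (Z)-3-iodoprop-2-enoate
Product: 8 (Z)-3-iodoprop-2-en-1-ol
Conditions: i-Bu2AlH (2.2 equiv), CH2Cl2, −78 °C; aqueous potassium sodium tartrate
Reagents that add atoms: none
Why: Hydride reduction of the ester through the aldehyde to the allylic alcohol at low temperature, which should leave the C–I bond and the Z geometry intact.

Step 5
Reactants: 8 (Z)-3-iodoprop-2-en-1-ol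
Product: 9 (Z)-3-bromo-1-iodoprop-1-ene
Conditions: CBr4, PPh3, CH2Cl2, 0 °C, dark
Reagents that add atoms: tetrabromomethane, BrC(Br)(Br)Br
Why: Appel reaction, in which bromide displaces the alkoxyphosphonium group at the primary allylic carbon while the Z-iodoalkene is untouched; the bromide is used freshly.

Step 6
Reactants: 6 (R)-5-(tert-butyldimethylsilyloxy)-2-methylcyclohex-2-en-1-one, 10 vinylmagnesium bromide, 9 (Z)-3-bromo-1-iodoprop-1-ene
Product: 12 (2S,3S,5R)-5-(tert-butyldimethylsilyloxy)-3-ethenyl-2-[(2Z)-3-iodoprop-2-en-1-yl]-2-methylcyclohexan-1-one, via bromomagnesium enolate 11 (not isolated)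
Conditions: 10 (1.3 equiv), CuI (10 mol%), THF, −78 → −40 °C; then HMPA, 9 (2 equiv), −40 → 0 °C
Reagents that add atoms: none
Why: Catalytic CuI converts 10 into a vinylcopper species that adds 1,4 to enone 6 and gives the regiodefined bromomagnesium enolate 11, which, once HMPA is added, is C-allylated by SN2 displacement of the allylic bromide of 9, forming C9–C10 and then C5–C6. The closest known reaction type is the copper-catalysed conjugate addition of Grignard reagents to 2-methylcyclohex-2-enones with trapping of the enolate by an allylic halide in the same flask. No ring closes. C10 is set by substrate control from C2: the vinyl group should enter axially on the enone half-chair anti to the C2 silyloxy group (1,3-trans). C5 is set by the new C10 centre: the electrophile should approach the enolate face opposite the adjacent vinyl group (1,2-trans), which leaves the methyl group cis to vinyl. The step needs 1,4- over 1,2-addition (secured by copper), alkylation at C5 only (the enolate is formed regiospecifically and trapped cold before proton exchange toward C3, which would also expel the C2 silyloxy group) and reaction at the CH2Br terminus (the sp2 C–I bond is inert to the enolate).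

Step 7
Reactants: 12 (2S,3S,5R)-5-(tert-butyldimethylsilyloxy)-3-ethenyl-2-[(2Z)-3-iodoprop-2-en-1-yl]-2-methylcyclohexan-1-one
Product: 14 (1R,2S,5R)-5-(tert-butyldimethylsilyloxy)-2-[(2Z)-3-iodoprop-2-en-1-yl]-2-methyl-3-oxocyclohexane-1-carbaldehyde, via vicinal diol 13 (not isolated)
Conditions: OsO4 (2 mol%), NaIO4 (4 equiv), 2,6-lutidine, dioxane/H2O (3:1), rt
Reagents that add atoms: osmium tetroxide, O=[Os](=O)(=O)=O, reoxidised by sodium periodate, [Na+].[O-]I(=O)(=O)=O
Why: Lemieux–Johnson oxidation, in which OsO4 should dihydroxylate the monosubstituted vinyl group in preference to the electron-poor Z-iodoalkene and periodate cleaves the diol to the C9 aldehyde, with 2,6-lutidine buffering the medium so that the aldehyde α-centre C10 is not epimerised.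

Step 8
Reactants: 14 (1R,2S,5R)-5-(tert-butyldimethylsilyloxy)-2-[(2Z)-3-iodoprop-2-en-1-yl]-2-methyl-3-oxocyclohexane-1-carbaldehyde
Product: 15 (2α,5β,9α,10α)-2-(tert-butyldimethylsilyloxy)-9-hydroxy-11,12,13,15-tetranoreremophil-7-en-4-one
Conditions: CrCl2 (6 equiv), NiCl2 (2 mol%), degassed DMSO, rt
Reagents that add atoms: none
Why: Nozaki–Hiyama–Kishi reaction, in which zerovalent nickel inserts into the C8–I bond, the alkenyl group passes to trivalent chromium and adds only to the aldehyde (the hindered C4 ketone is inert), closing ring B at C8–C9 in a 6-exo-trig carbonyl addition; the chromium-bound oxygen should take the pseudoequatorial site away from the axial C14 methyl and so give the 9α-alcohol.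

Step 9
Reactants: 15 (2α,5β,9α,10α)-2-(tert-butyldimethylsilyloxy)-9-hydroxy-11,12,13,15-tetranoreremophil-7-en-4-one
Product: 16 (2α,5β,9α,10α)-2-(tert-butyldimethylsilyloxy)-11,12,13-trinoreremophila-4(15),7-dien-9-ol
Conditions: Zn, CH2Br2, TiCl4 (pre-formed reagent, excess), THF/CH2Cl2, 0 °C → rt
Reagents that add atoms: dibromomethane, BrCBr
Why: Takai–Lombardo methylenation, whose zinc/titanium methylene reagent is non-basic, so the hindered α-quaternary ketone should be methylenated without enolisation toward C3 and loss of the β-silyloxy group, the C9 hydroxyl being carried as its metal alkoxide.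

Step 10
Reactants: 16 (2α,5β,9α,10α)-2-(tert-butyldimethylsilyloxy)-11,12,13-trinoreremophila-4(15),7-dien-9-ol
Product: 17 (2α,5β,7α,8α,9α,10α)-2-(tert-butyldimethylsilyloxy)-7,8-epoxy-11,12,13-trinoreremophil-4(15)-en-9-ol
Conditions: VO(acac)2 (5 mol%), t-BuOOH, CH2Cl2, 0 °C → rt
Reagents that add atoms: tert-butyl hydroperoxide, CC(C)(C)OO
Why: Vanadium-catalysed hydroxyl-directed epoxidation, in which the C9 vanadate ester delivers oxygen to the allylic C7=C8 bond on the α face (syn to the hydroxyl and remote from the axial C14 methyl) while the isolated methylene group is left alone.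

Step 11
Reactants: 17 (2α,5β,7α,8α,9α,10α)-2-(tert-butyldimethylsilyloxy)-7,8-epoxy-11,12,13-trinoreremophil-4(15)-en-9-ol
Product: 18 (2α,4β,5β,7α,8α,9α,10α)-2-(tert-butyldimethylsilyloxy)-7,8-epoxy-11,12,13-trinoreremophilan-9-ol
Conditions: Mn(dpm)3 (10 mol%; dpm = 2,2,6,6-tetramethylheptane-3,5-dionate), PhSiH3, t-BuOOH, i-PrOH, rt
Reagents that add atoms: none
Why: Mukaiyama-type hydrogen-atom-transfer hydrogenation, in which a manganese hydride gives H to the methylene carbon of the 1,1-disubstituted alkene and the tertiary C4 radical should take up the second hydrogen along the axial direction, so that the new methyl group becomes equatorial and cis to C14 and not syn-axial to the C2 silyloxy group; epoxide and hydroxyl are inert.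

Step 12
Reactants: 18 (2α,4β,5β,7α,8α,9α,10α)-2-(tert-butyldimethylsilyloxy)-7,8-epoxy-11,12,13-trinoreremophilan-9-ol, 19 isopropenylmagnesium bromide
Product: 20 (2α,4β,5β,7β,8α,9α,10α)-2-(tert-butyldimethylsilyloxy)eremophil-11-ene-8,9-diol
Conditions: 19 (4 equiv), CuI (20 mol%), THF, −30 → 0 °C
Reagents that add atoms: none
Why: Copper-catalysed Grignard opening of an epoxide, in which, after deprotonation of the C9 hydroxyl, the isopropenylcopper species should attack C7 from the β face with inversion (Fürst–Plattner trans-diaxial opening through a chair-like transition state, whereas attack at C8 would need a twist-boat and is flanked by the C9 alkoxide), placing isopropenyl 7β-axial and hydroxyl 8α-axial.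

Step 13
Reactants: 20 (2α,4β,5β,7β,8α,9α,10α)-2-(tert-butyldimethylsilyloxy)eremophil-11-ene-8,9-diol, 21 (Z)-3-methylpent-2-enoic acid
Product: 23 (2α,4β,5β,7β,8α,9α,10α)-2-(tert-butyldimethylsilyloxy)-8-hydroxyeremophil-11-en-9-yl (2Z)-3-methylpent-2-enoate, via mixed anhydride 22 (not isolated)
Conditions: 21 (1.3 equiv), 2,4,6-trichlorobenzoyl chloride, Et3N, toluene, rt; then 20, DMAP, 0 °C → rt
Reagents that add atoms: 2,4,6-trichlorobenzoyl chloride, O=C(Cl)c1c(Cl)cc(Cl)cc1Cl (aroyl group in intermediate 22 only)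
Why: Yamaguchi esterification, in which the acylpyridinium formed from the mixed anhydride and DMAP should acylate the equatorial C9 hydroxyl faster than the axial C8 hydroxyl, which is screened by the syn-axial hydrogens at C6 and C10, and should transfer the β,β-disubstituted Z-enoyl group without change of geometry at low temperature.

Step 14
Reactants: 23 (2α,4β,5β,7β,8α,9α,10α)-2-(tert-butyldimethylsilyloxy)-8-hydroxyeremophil-11-en-9-yl (2Z)-3-methylpent-2-enoate
Product: 24 (2α,4β,5β,7β,8α,9α,10α)-2,8-dihydroxyeremophil-11-en-9-yl (2Z)-3-methylpent-2-enoate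
Conditions: HF·pyridine, pyridine/THF, 0 °C → rt
Reagents that add atoms: none
Why: Fluoride-mediated cleavage of the silyl ether under buffered, non-basic conditions, chosen so that the C9 ester should not migrate to the neighbouring C8 hydroxyl and the isopropenyl group is left alone.

Compound list
1 | (R)-(−)-carvone, (5R)-2-methyl-5-(prop-1-en-2-yl)cyclohex-2-en-1-one | CC1=CC[C@H](CC1=O)C(C)=C | starting material
2 | (5R)-5-(1-hydroperoxy-1-methoxyethyl)-2-methylcyclohex-2-en-1-one (either configuration at the peroxy carbon) | CC1=CC[C@H](CC1=O)C(C)(OC)OO | intermediate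
3 | 1-methoxy-1-[(1R)-4-methyl-5-oxocyclohex-3-en-1-yl]ethyl peroxyacetate | CC1=CC[C@H](CC1=O)C(C)(OC)OOC(C)=O | intermediate
4 | (R)-5-acetoxy-2-methylcyclohex-2-en-1-one | CC1=CC[C@@H](OC(C)=O)CC1=O | intermediate
5 | (R)-5-hydroxy-2-methylcyclohex-2-en-1-one | CC1=CC[C@@H](O)CC1=O | intermediate
6 | (R)-5-(tert-butyldimethylsilyloxy)-2-methylcyclohex-2-en-1-one | CC1=CC[C@@H](O[Si](C)(C)C(C)(C)C)CC1=O | intermediate
7 | ethyl (Z)-3-iodoprop-2-enoate | CCOC(=O)/C=C\I | starting material
8 | (Z)-3-iodoprop-2-en-1-ol | OC/C=C\I | intermediate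
9 | (Z)-3-bromo-1-iodoprop-1-ene | BrC/C=C\I | intermediate
10 | vinylmagnesium bromide | C=C[Mg]Br | starting material
11 | bromomagnesium (3S,5R)-5-(tert-butyldimethylsilyloxy)-3-ethenyl-2-methylcyclohex-1-en-1-olate (vinyl trans to the silyloxy group) | CC1=C(O[Mg]Br)C[C@H](O[Si](C)(C)C(C)(C)C)C[C@H]1C=C | intermediate
12 | (2S,3S,5R)-5-(tert-butyldimethylsilyloxy)-3-ethenyl-2-[(2Z)-3-iodoprop-2-en-1-yl]-2-methylcyclohexan-1-one (vinyl trans to silyloxy and to the iodoallyl arm, cis to methyl) | I/C=C\C[C@]1(C)C(=O)C[C@H](O[Si](C)(C)C(C)(C)C)C[C@H]1C=C | intermediate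
13 | 1,2-diol from 12 (vinyl replaced by 1,2-dihydroxyethyl, ring configurations as in 12, either configuration at the new carbinol) | I/C=C\C[C@]1(C)C(=O)C[C@H](O[Si](C)(C)C(C)(C)C)C[C@H]1C(O)CO | intermediate
14 | (1R,2S,5R)-5-(tert-butyldimethylsilyloxy)-2-[(2Z)-3-iodoprop-2-en-1-yl]-2-methyl-3-oxocyclohexane-1-carbaldehyde | I/C=C\C[C@]1(C)C(=O)C[C@H](O[Si](C)(C)C(C)(C)C)C[C@H]1C=O | intermediate
15 | (2α,5β,9α,10α)-2-(tert-butyldimethylsilyloxy)-9-hydroxy-11,12,13,15-tetranoreremophil-7-en-4-one (trans-fused; C7=C8 in ring B) | C1=CC[C@]2(C)C(=O)C[C@H](O[Si](C)(C)C(C)(C)C)C[C@H]2[C@@H]1O | intermediate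
16 | (2α,5β,9α,10α)-2-(tert-butyldimethylsilyloxy)-11,12,13-trinoreremophila-4(15),7-dien-9-ol | C1=CC[C@]2(C)C(=C)C[C@H](O[Si](C)(C)C(C)(C)C)C[C@H]2[C@@H]1O | intermediate
17 | (2α,5β,7α,8α,9α,10α)-2-(tert-butyldimethylsilyloxy)-7,8-epoxy-11,12,13-trinoreremophil-4(15)-en-9-ol | C1[C@]2(C)C(=C)C[C@H](O[Si](C)(C)C(C)(C)C)C[C@H]2[C@H](O)[C@@H]3O[C@H]13 | intermediate
18 | (2α,4β,5β,7α,8α,9α,10α)-2-(tert-butyldimethylsilyloxy)-7,8-epoxy-11,12,13-trinoreremophilan-9-ol | C1[C@]2(C)[C@@H](C)C[C@H](O[Si](C)(C)C(C)(C)C)C[C@H]2[C@H](O)[C@@H]3O[C@H]13 | intermediate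
19 | isopropenylmagnesium bromide | C=C(C)[Mg]Br | starting material
20 | (2α,4β,5β,7β,8α,9α,10α)-2-(tert-butyldimethylsilyloxy)eremophil-11-ene-8,9-diol | C=C(C)[C@H]1C[C@]2(C)[C@@H](C)C[C@H](O[Si](C)(C)C(C)(C)C)C[C@H]2[C@H](O)[C@@H]1O | intermediate
21 | (Z)-3-methylpent-2-enoic acid | CC/C(C)=C\C(=O)O | starting material
22 | (Z)-3-methylpent-2-enoic 2,4,6-trichlorobenzoic anhydride | CC/C(C)=C\C(=O)OC(=O)c1c(Cl)cc(Cl)cc1Cl | intermediate
23 | (2α,4β,5β,7β,8α,9α,10α)-2-(tert-butyldimethylsilyloxy)-8-hydroxyeremophil-11-en-9-yl (2Z)-3-methylpent-2-enoate | C=C(C)[C@H]1C[C@]2(C)[C@@H](C)C[C@H](O[Si](C)(C)C(C)(C)C)C[C@H]2[C@H](OC(=O)/C=C(/C)CC)[C@@H]1O | intermediate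
24 | (2α,4β,5β,7β,8α,9α,10α)-2,8-dihydroxyeremophil-11-en-9-yl (2Z)-3-methylpent-2-enoate; (2S,4S,5R,7R,8R,9S,10R) | C=C(C)[C@H]1C[C@]2(C)[C@@H](C)C[C@H](O)C[C@H]2[C@H](OC(=O)/C=C(/C)CC)[C@@H]1O | target

Total step count: 14. Longest linear sequence: 12 steps (steps 1–3 and 6–14).

Steps most likely to fail

Step 12. The branched sp2 nucleophile must reach C7 along the axial direction past the syn-axial C14 methyl, so opening may be slow, and bromohydrin formation or attack at C8 may compete. The fallback sets out from 18 and brings the carbon in as a slim sp nucleophile. Opening with diethyl(trimethylsilylethynyl)aluminium (from trimethylsilylacetylene, n-BuLi and Et2AlCl, toluene, 0 °C) should give, by the same trans-diaxial course, (2α,4β,5β,7β,8α,9α,10α)-2-(tert-butyldimethylsilyloxy)-7-(trimethylsilylethynyl)-11,12,13-trinoreremophilane-8,9-diol F1. K2CO3 in MeOH removes the C-silyl group to give the 7β-ethynyl diol F2. Zirconium-catalysed methylalumination of the terminal alkyne (Me3Al, Cp2ZrCl2, CH2Cl2), followed by protonolysis of the alkenylalane, converts ethynyl into isopropenyl and returns to 20.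

Step 13. Acylation may be unselective between the C8 and C9 hydroxyls, may go on to the diester, or the acyl group may migrate or lose its Z geometry. The fallback sets out from 20 and 21 and uses tin-directed acylation. Diol 20 is heated with Bu2SnO in toluene with removal of water to give the 8,9-O-dibutylstannylene acetal F3, which activates the equatorial oxygen of a cis-diol. Acid 21 is converted separately with 1-chloro-N,N,2-trimethylprop-1-en-1-amine in CH2Cl2 into (Z)-3-methylpent-2-enoyl chloride F4. The two are combined at 0 °C without amine base, which should acylate the C9 oxygen and return to 23.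

Step 8. Facial selectivity at the aldehyde may be poor, so that the 9β-alcohol predominates and would misdirect the epoxidation. The fallback sets out from 14 and sets C9 after ring closure by inversion. The 9β-epimer of 15, alcohol F5, obtained under the step 8 conditions, is methylenated as in step 9 to the 9β-dienol F6. A Mitsunobu reaction (4-nitrobenzoic acid, PPh3, diisopropyl azodicarboxylate, THF) inverts C9 and gives the 9α-(4-nitrobenzoate) F7. Methanolysis (K2CO3, MeOH), now safe because the C4 ketone is gone, returns to 16.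

Further compounds
F1 | step 12 | (2α,4β,5β,7β,8α,9α,10α)-2-(tert-butyldimethylsilyloxy)-7-(trimethylsilylethynyl)-11,12,13-trinoreremophilane-8,9-diol | C[Si](C)(C)C#C[C@H]1C[C@]2(C)[C@@H](C)C[C@H](O[Si](C)(C)C(C)(C)C)C[C@H]2[C@H](O)[C@@H]1O
F2 | step 12 | (2α,4β,5β,7β,8α,9α,10α)-2-(tert-butyldimethylsilyloxy)-7-ethynyl-11,12,13-trinoreremophilane-8,9-diol | C#C[C@H]1C[C@]2(C)[C@@H](C)C[C@H](O[Si](C)(C)C(C)(C)C)C[C@H]2[C@H](O)[C@@H]1O
F3 | step 13 | 8α,9α-O-dibutylstannylene acetal of diol 20 | C=C(C)[C@H]1C[C@]2(C)[C@@H](C)C[C@H](O[Si](C)(C)C(C)(C)C)C[C@H]2[C@@H]3O[Sn](CCCC)(CCCC)O[C@H]13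
F4 | step 13 | (Z)-3-methylpent-2-enoyl chloride | CC/C(C)=C\C(Cl)=O
F5 | step 8 | (2α,5β,9β,10α)-2-(tert-butyldimethylsilyloxy)-9-hydroxy-11,12,13,15-tetranoreremophil-7-en-4-one | C1=CC[C@]2(C)C(=O)C[C@H](O[Si](C)(C)C(C)(C)C)C[C@H]2[C@H]1O
F6 | step 8 | (2α,5β,9β,10α)-2-(tert-butyldimethylsilyloxy)-11,12,13-trinoreremophila-4(15),7-dien-9-ol | C1=CC[C@]2(C)C(=C)C[C@H](O[Si](C)(C)C(C)(C)C)C[C@H]2[C@H]1O
F7 | step 8 | (2α,5β,9α,10α)-2-(tert-butyldimethylsilyloxy)-11,12,13-trinoreremophila-4(15),7-dien-9-yl 4-nitrobenzoate | C1=CC[C@]2(C)C(=C)C[C@H](O[Si](C)(C)C(C)(C)C)C[C@H]2[C@@H]1OC(=O)c1ccc(cc1)[N+](=O)[O-]
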